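## Retrosynthetic overview

1. Ring bromochloride ⇐ trans-diaxial ring bromohydrin (Br on the tertiary, OH on the secondary carbon): deoxychlorination through a bromonium ion, then diaxial→diequatorial Br/Cl interchange.
2. 3-Bromo-2,2-dimethyloxane ⇐ 2-(2-hydroxypropan-2-yl)oxolane: bromide-terminated ring expansion through a bicyclic epoxonium ion (key step); the same reagent opens the ring epoxide.
3. Oxolane carbinol with ring epoxide ⇐ (R,R)-α-bisabolol: double reagent-controlled epoxidation and 5-exo epoxy-alcohol cyclisation.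
4. (R,R)-α-Bisabolol ⇐ (R)-4-acetyl-1-methylcyclohexene + homoprenyl zinc reagent (catalytic asymmetric addition) ⇐ isoprene + methyl vinyl ketone (catalytic asymmetric Diels–Alder).
5. Ring order: cyclohexene (Diels–Alder), then oxolane (epoxide opening), then oxane (ring expansion of the oxolane).

Assumption: the sense of induction of each chiral catalyst is taken from its accepted model and checked on the first chiral intermediate; if it proves opposite, the mirror-image catalyst is used.

## Route

Step 1
Reactants: 1 isoprene (2-methylbuta-1,3-diene), 2 methyl vinyl ketone (but-3-en-2-one)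
Product: 3 (R)-1-(4-methylcyclohex-3-en-1-yl)ethan-1-one
Conditions: (S)-o-tolyl-oxazaborolidinium triflimide (Corey type, 10 mol%), CH2Cl2, −40 °C, 24 h
Reagents that add atoms: none
Why: Catalytic enantioselective Diels–Alder reaction in which the cationic oxazaborolidine activates the enone and blocks one face, isoprene adds with para regioselectivity, and the catalyst sets the ring stereocentre as (R).

Step 2
Reactants: 3 (R)-1-(4-methylcyclohex-3-en-1-yl)ethan-1-one, 4 5-bromo-2-methylpent-2-ene
Product: 7 (2R)-6-methyl-2-[(1R)-4-methylcyclohex-3-en-1-yl]hept-5-en-2-ol, via homoprenylmagnesium bromide 5 (not isolated), via bis(homoprenyl)zinc 6 (not isolated)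
Conditions: 4, Mg, THF, 40 °C; ZnCl2 (0.5 equiv), then 1,4-dioxane, filter; 3, Ti(OiPr)4 (1.2 equiv), bis(10-camphorsulfonamide) diol ligand of trans-cyclohexane-1,2-diamine (enantiomer giving Re-face attack, 10 mol%), PhMe/hexane, 23 °C, 24 h; aq. NH4Cl
Reagents that add atoms: none
Why: Catalytic asymmetric 1,2-addition of a dialkylzinc to a methyl ketone (Ti(OiPr)4/bis(sulfonamide) diol catalysis), in which the chiral titanium complex delivers the homoprenyl group to the Re face of a ketone whose methyl and α-branched cyclohexenyl groups are sterically well differentiated, so the tertiary carbinol centre is set as (R) by the catalyst and not by the remote ring centre.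

Step 3
Reactants: 7 (2R)-6-methyl-2-[(1R)-4-methylcyclohex-3-en-1-yl]hept-5-en-2-ol
Product: 9 2-[(2R,5R)-5-methyl-5-[(1S,3R,6R)-6-methyl-7-oxabicyclo[4.1.0]heptan-3-yl]oxolan-2-yl]propan-2-ol, via bis-epoxide 8 (not isolated)
Conditions: ent-Shi ketone (L-fructose-derived, 40 mol%), Oxone (2KHSO5·KHSO4·K2SO4, 3 equiv), K2CO3, Bu4NHSO4 (5 mol%), MeCN/dimethoxymethane/aq. Na2B4O7–Na2EDTA buffer (pH 10.5), 0 °C; then PPTS (10 mol%), CH2Cl2, 0 °C
Reagents that add atoms: potassium peroxymonosulfate KHSO5 (from Oxone) OOS(=O)(=O)[O-].[K+]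
Why: Shi asymmetric epoxidation (chiral dioxirane, spiro transition state) converts both trisubstituted olefins under reagent control into the (S)-side-chain epoxide and the ring epoxide trans to the side chain, and mild acid then lets the tertiary hydroxyl open the side-chain epoxide 5-exo at its secondary carbon with inversion (epoxy-alcohol cyclisation), which sets the (R)-configured oxolane CH.

Step 4
Reactants: 9 2-[(2R,5R)-5-methyl-5-[(1S,3R,6R)-6-methyl-7-oxabicyclo[4.1.0]heptan-3-yl]oxolan-2-yl]propan-2-ol
Product: 12 (1S,2S,5R)-2-bromo-5-[(2R,5S)-5-bromo-2,6,6-trimethyloxan-2-yl]-2-methylcyclohexan-1-ol, via tertiary bromide oxolane 10 (not isolated), via oxane silyl ether 11 (not isolated)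
Conditions: TMSBr (3 equiv), ZnBr2 (20 mol%), CH2Cl2, −78 → 0 °C, 3 h; then aq. citric acid, THF, 0 °C
Reagents that add atoms: bromotrimethylsilane C[Si](C)(C)Br
Why: Proposed new method: bromide-terminated ring expansion of a 2-(2-hydroxypropan-2-yl)oxolane, in which TMSBr (and the HBr it releases) turns the tertiary carbinol into a leaving group that ZnBr2 ionises with backside help from the ring oxygen to a bicyclic epoxonium (1-oxoniabicyclo[3.1.0]hexane) ion; bromide return at the tertiary carbon only gives the re-ionisable tertiary bromide 10, whereas SN2 attack at the secondary carbon with inversion is practically irreversible and gives the less strained oxane with the equatorial (S)-C–Br, while the same reagent opens the ring epoxide at its tertiary carbon (Markovnikov, trans-diaxial) to the bromohydrin; the closest known reaction type is the Zn(OAc)2-mediated ring expansion of tetrahydrofurfuryl sulfonates to 3-acyloxytetrahydropyrans through bicyclic oxonium ions, which has not been shown for tertiary carbinols or with bromide as the terminating nucleophile.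

Step 5
Reactants: 12 (1S,2S,5R)-2-bromo-5-[(2R,5S)-5-bromo-2,6,6-trimethyloxan-2-yl]-2-methylcyclohexan-1-ol
Product: 14 deoxycaespitol (3S,6R)-3-bromo-6-[(1R,3R,4R)-3-bromo-4-chloro-4-methylcyclohexyl]-2,2,6-trimethyloxane, via diaxial bromochloride 13 (not isolated)
Conditions: SOCl2 (1.5 equiv), CH2Cl2, −20 → 23 °C; evaporate; then PhMe, 80 °C, 2 h
Reagents that add atoms: thionyl chloride O=S(Cl)Cl
Why: Deoxychlorination with neighbouring-group participation, in which the chlorosulfite ionises with anchimeric help from the trans-diaxial tertiary bromide to the bromonium ion on the ring face cis to the oxanyl group, chloride opens it either at the tertiary carbon (giving 14 directly) or at the secondary carbon (giving diaxial 13), and heating then drives the diaxial-to-diequatorial 1,2-interchange of vicinal bromochlorides (recalled precedent: 5α-bromo-6β-chloro steroids and isocaespitol to caespitol) so that Cl ends on the tertiary and Br on the secondary carbon, both equatorial.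

## Compound list

1 | isoprene (2-methylbuta-1,3-diene) | C=CC(C)=C | starting material
2 | methyl vinyl ketone (but-3-en-2-one) | CC(=O)C=C | starting material
3 | (R)-1-(4-methylcyclohex-3-en-1-yl)ethan-1-one | CC(=O)[C@@H]1CCC(C)=CC1 | intermediate
4 | 5-bromo-2-methylpent-2-ene (homoprenyl bromide) | CC(C)=CCCBr | starting material
5 | (4-methylpent-3-en-1-yl)magnesium bromide | CC(C)=CCC[Mg]Br | intermediate
6 | bis(4-methylpent-3-en-1-yl)zinc | CC(C)=CCC[Zn]CCC=C(C)C | intermediate
7 | (2R)-6-methyl-2-[(1R)-4-methylcyclohex-3-en-1-yl]hept-5-en-2-ol ((R,R)-α-bisabolol) | CC(C)=CCC[C@@](C)(O)[C@@H]1CCC(C)=CC1 | intermediate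
8 | (2R)-4-[(2S)-3,3-dimethyloxiran-2-yl]-2-[(1S,3R,6R)-6-methyl-7-oxabicyclo[4.1.0]heptan-3-yl]butan-2-ol | CC1(C)O[C@H]1CC[C@@](C)(O)[C@@H]2CC[C@@]3(C)O[C@H]3C2 | intermediate
9 | 2-[(2R,5R)-5-methyl-5-[(1S,3R,6R)-6-methyl-7-oxabicyclo[4.1.0]heptan-3-yl]oxolan-2-yl]propan-2-ol | CC(C)(O)[C@H]1CC[C@@](C)(O1)[C@@H]2CC[C@@]3(C)O[C@H]3C2 | intermediate
10 | (2R,5R)-2-(2-bromopropan-2-yl)-5-methyl-5-[(1R,3S,4S)-4-bromo-4-methyl-3-(trimethylsilyloxy)cyclohexyl]oxolane | CC(C)(Br)[C@H]1CC[C@@](C)(O1)[C@@H]2CC[C@](C)(Br)[C@@H](O[Si](C)(C)C)C2 | intermediate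
11 | (3S,6R)-3-bromo-6-[(1R,3S,4S)-4-bromo-4-methyl-3-(trimethylsilyloxy)cyclohexyl]-2,2,6-trimethyloxane | CC1(C)O[C@@](C)([C@@H]2CC[C@](C)(Br)[C@@H](O[Si](C)(C)C)C2)CC[C@@H]1Br | intermediate
12 | (1S,2S,5R)-2-bromo-5-[(2R,5S)-5-bromo-2,6,6-trimethyloxan-2-yl]-2-methylcyclohexan-1-ol | CC1(C)O[C@@](C)([C@@H]2CC[C@](C)(Br)[C@@H](O)C2)CC[C@@H]1Br | intermediate
13 | (3S,6R)-3-bromo-6-[(1R,3S,4S)-4-bromo-3-chloro-4-methylcyclohexyl]-2,2,6-trimethyloxane | CC1(C)O[C@@](C)([C@@H]2CC[C@](C)(Br)[C@@H](Cl)C2)CC[C@@H]1Br | intermediate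
14 | deoxycaespitol, (3S,6R)-3-bromo-6-[(1R,3R,4R)-3-bromo-4-chloro-4-methylcyclohexyl]-2,2,6-trimethyloxane | CC1(C)O[C@@](C)([C@@H]2CC[C@@](C)(Cl)[C@H](Br)C2)CC[C@@H]1Br | target

## Step count and risks

Total step count: 5. Longest linear sequence: 5 steps (1 + 2 → 14).

**Step 4 (proposed new ring expansion).** The tertiary cation may eliminate or undergo a hydride shift, or the tertiary bromide 10 may not funnel to the oxane. The fallback uses known chemistry, sets out from 7 and comes back at 12. Compound 7 is cyclised with 2,4,4,6-tetrabromocyclohexa-2,5-dienone in MeNO2 at 0 °C (bromonium-induced 6-endo etherification of the hydroxyl-assisted side-chain olefin, chair transition state with equatorial cyclohexenyl and Br). This gives the bromo-oxane olefin (3S,6R)-3-bromo-2,2,6-trimethyl-6-[(1R)-4-methylcyclohex-3-en-1-yl]oxane F1, which is separated from the oxolane isomer. ent-Shi epoxidation of the ring olefin then gives the epoxide (3S,6R)-3-bromo-2,2,6-trimethyl-6-[(1S,3R,6R)-6-methyl-7-oxabicyclo[4.1.0]heptan-3-yl]oxane F2. TMSBr (1.1 equiv, CH2Cl2, −78 °C, then aq. citric acid) opens the epoxide at the tertiary carbon to 12.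

**Step 5 (deoxychlorination and Br/Cl interchange).** The bromonium/chloride pair may collapse mainly to diaxial 13, whose thermal interchange to 14 could be incomplete or accompanied by HBr loss and halide scrambling.

**Step 2 (asymmetric addition to a dialkyl ketone).** Diastereoselectivity may be modest because the ketone is not aryl or conjugated. The fallback sets out from 3 and comes back at 7.
- Catalytic asymmetric allylboration of 3 (allyl-B(OiPr)2, the 3,3'-dibromo-BINOL enantiomer giving Re-face transfer, t-BuOH, PhMe) gives the homoallylic alcohol (2R)-2-[(1R)-4-methylcyclohex-3-en-1-yl]pent-4-en-2-ol F3.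
- 9-BBN, then NaOH/H2O2, hydroborates only the terminal olefin and gives the diol (4R)-4-[(1R)-4-methylcyclohex-3-en-1-yl]pentane-1,4-diol F4.
- TEMPO/PhI(OAc)2 oxidises the primary alcohol to the lactol (5R)-5-methyl-5-[(1R)-4-methylcyclohex-3-en-1-yl]oxolan-2-ol F5.
- Wittig olefination with isopropylidenetriphenylphosphorane (from isopropyltriphenylphosphonium iodide and n-BuLi, THF) gives 7.

## Further compounds

F1 | step 4 | (3S,6R)-3-bromo-2,2,6-trimethyl-6-[(1R)-4-methylcyclohex-3-en-1-yl]oxane | CC1(C)O[C@@](C)([C@@H]2CCC(C)=CC2)CC[C@@H]1Br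
F2 | step 4 | (3S,6R)-3-bromo-2,2,6-trimethyl-6-[(1S,3R,6R)-6-methyl-7-oxabicyclo[4.1.0]heptan-3-yl]oxane | CC1(C)O[C@@](C)([C@@H]2CC[C@@]3(C)O[C@H]3C2)CC[C@@H]1Br
F3 | step 2 | (2R)-2-[(1R)-4-methylcyclohex-3-en-1-yl]pent-4-en-2-ol | C=CC[C@@](C)(O)[C@@H]1CCC(C)=CC1
F4 | step 2 | (4R)-4-[(1R)-4-methylcyclohex-3-en-1-yl]pentane-1,4-diol | OCCC[C@@](C)(O)[C@@H]1CCC(C)=CC1
F5 | step 2 | (5R)-5-methyl-5-[(1R)-4-methylcyclohex-3-en-1-yl]oxolan-2-ol | OC1CC[C@@](C)(O1)[C@@H]2CCC(C)=CC2
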